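**Retrosynthetic overview**
1. Target ⇒ phenol desilylation, α-face epoxidation of C8=C9 and acylation of the 6β-OH ⇒ dauc-8-ene-4β,6β-diol + O-silyl vanillic acid (built from catechol).
2. Diol ⇒ radical opening at C5 of a 5β,6β-epoxide, itself made by OH-directed epoxidation ⇒ dauca-5,8-dien-4β-ol.
3. Dienol ⇒ divinylcyclopropane–cycloheptadiene shift (C1–C10 bond, ring B, quaternary C1) ⇒ Pd-catalysed Negishi coupling (C5–C6 bond) of a cis-vinylcyclopropylzinc with an (R)-2-bromocyclopentenol.
4. The cyclopropane comes from propargyl alcohol (carbomagnesiation/iodination, asymmetric Simmons–Smith, oxidation/Wittig). The bromocyclopentenol comes from 2-bromo-3-methylcyclopentenone by catalytic asymmetric isopropyl addition.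
5. Ring order: ring A (bought) → cyclopropane (fragment 1) → ring B by ring expansion → transient 5,6-oxirane → final 8,9-oxirane.

Assumption: 2-bromo-3-methylcyclopent-2-en-1-one is taken as purchasable. Positions use daucane numbering: C1 quaternary fusion carbon with CH3, C2, C3, C4 carbinol with isopropyl, C5 fusion CH, C6 CH–O, C7, C8 C–CH3, C9, C10. β is the face of the C1 methyl.

**Fragment 1 (cyclopropane)**

Step 1
Reactants: 1 prop-2-yn-1-ol
Product: 3 (Z)-3-iodo-2-methylprop-2-en-1-ol, via vinylmagnesium alkoxide 2 (not isolated)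
Conditions: MeMgBr (2.5 equiv), CuI (10 mol %), THF/Et2O, −20 °C to rt; then NIS, 0 °C; aq. work-up
Reagents that add atoms: methylmagnesium bromide C[Mg]Br; N-iodosuccinimide O=C1CCC(=O)N1I
Why: Copper-catalysed, alkoxide-directed anti-carbomagnesiation puts CH3 on the internal carbon and magnesium on the terminal carbon inside a five-membered chelate, and iodinolysis with retention gives only the Z-iodoalkene with iodine cis to CH2OH.

Step 2
Reactants: 3 (Z)-3-iodo-2-methylprop-2-en-1-ol
Product: 4 [(1R,2R)-2-iodo-1-methylcyclopropyl]methanol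
Conditions: Et2Zn, CH2I2, DME, (4R,5R)-2-butyl-N,N,N′,N′-tetramethyl-1,3,2-dioxaborolane-4,5-dicarboxamide (1.2 equiv), CH2Cl2, −10 °C to rt
Reagents that add atoms: diiodomethane ICI
Why: In this Charette asymmetric Simmons–Smith cyclopropanation the chiral dioxaborolane holds the zinc alkoxide of 3 so that Zn(CH2I)2 delivers CH2 (future C7) to one alkene face, and the syn-stereospecific addition keeps iodine cis to CH2OH and sets both ring stereocentres (future C6 and C8) as 1R,2R.

Step 3
Reactants: 4 [(1R,2R)-2-iodo-1-methylcyclopropyl]methanol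
Product: 6 (1R,2R)-1-ethenyl-2-iodo-1-methylcyclopropane, via cyclopropanecarbaldehyde 5 (not isolated)
Conditions: (COCl)2, DMSO, CH2Cl2, −78 °C; Et3N; then Ph3P=CH2 (excess, from MePPh3Br/KOt-Bu, THF), −78 °C to rt
Reagents that add atoms: methyltriphenylphosphonium bromide C[P+](c1ccccc1)(c1ccccc1)c1ccccc1.[Br-]
Why: Swern oxidation followed by Wittig methylenation in the same flask avoids handling the volatile aldehyde, touches neither the C–I bond nor the two cyclopropane stereocentres, and creates no new stereocentre.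

**Fragment 2 (ring A)**

Step 4
Reactants: 7 2-bromo-3-methylcyclopent-2-en-1-one
Product: 8 (1R)-2-bromo-3-methyl-1-(propan-2-yl)cyclopent-2-en-1-ol
Conditions: i-PrMgBr (1.3 equiv, slow addition), CuBr·SMe2 (5 mol %), 1-[2-(dicyclohexylphosphino)ferrocenyl]ethyldiphenylphosphine (rev-Josiphos, 6 mol %) of the enantiomeric series that gives (1R)-8, t-BuOMe, −78 °C; aq. work-up
Reagents that add atoms: isopropylmagnesium bromide CC(C)[Mg]Br
Why: Proposed new method: enantioselective copper-catalysed 1,2-addition of a secondary Grignard reagent to a cyclic α-bromo-β,β-disubstituted enone, in which the monovalent copper–diphosphine complex is alkylated by i-PrMgBr and binds one face of the C=C bond while magnesium activates the carbonyl, the fully substituted β-carbon and the α-bromine block 1,4-transfer so that isopropyl goes to the Re face of the carbonyl carbon and sets C4 as R (both ligand antipodes are available, and the sense is to be established on the first run), and the ligand-accelerated path at −78 °C should outrun racemic addition, β-hydride reduction and Br/Mg exchange; the closest known reaction type is the copper/ferrocenyl-diphosphine-catalysed asymmetric 1,2-addition of primary β-branched Grignard reagents to acyclic α-bromo and α-methyl enones.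

**Union of fragments 1 and 2 (key step)**

Step 5
Reactants: 6 (1R,2R)-1-ethenyl-2-iodo-1-methylcyclopropane; 8 (1R)-2-bromo-3-methyl-1-(propan-2-yl)cyclopent-2-en-1-ol
Product: 12 (3R,8aR)-6,8a-dimethyl-3-(propan-2-yl)-1,2,3,5,8,8a-hexahydroazulen-3-ol, via cyclopropyllithium 9 (not isolated), via cyclopropylzinc bromide 10 (not isolated), via divinylcyclopropane carbinol 11 (not isolated)
Conditions: 6, t-BuLi (2.0 equiv), Et2O, −78 °C; ZnBr2, THF, −78 to 0 °C; then 8, Pd(OAc)2 (4 mol %), SPhos (8 mol %), THF, 50 °C; then TMEDA, toluene, 105 °C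
Reagents that add atoms: none
Why: In this Negishi cross-coupling the iodine–lithium exchange, the transmetalation to zinc and the palladium cycle all retain configuration at the cyclopropyl carbon and the SPhos catalyst tolerates the free tertiary alcohol, so the C5–C6 bond gives cis-divinylcyclopropane 11, whose Cope (divinylcyclopropane–cycloheptadiene) rearrangement through the only accessible boat transition state joins C10 to the α face of C1, closes ring B and sets quaternary C1 as R by chirality transfer from the cyclopropane.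

Step 6
Reactants: 12 (3R,8aR)-6,8a-dimethyl-3-(propan-2-yl)-1,2,3,5,8,8a-hexahydroazulen-3-ol
Product: 13 (1R,4R,5S,6R)-5,6-epoxydauc-8-en-4-ol
Conditions: VO(acac)2 (5 mol %), t-BuOOH (1.3 equiv), toluene, 0 °C to rt
Reagents that add atoms: tert-butyl hydroperoxide CC(C)(C)OO
Why: In this hydroxyl-directed vanadium-catalysed epoxidation of an allylic alcohol the peroxovanadate bound to the 4β-oxygen reaches only the adjacent C5=C6 bond and only from the β face, which sets C5 (S) and C6 (R) and leaves the remote C8=C9 alkene intact.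

Step 7
Reactants: 13 (1R,4R,5S,6R)-5,6-epoxydauc-8-en-4-ol
Product: 14 (3R,3aS,4R,8aR)-6,8a-dimethyl-3-(propan-2-yl)-1,2,3,3a,4,5,8,8a-octahydroazulene-3,4-diol
Conditions: Cp2TiCl2 [(C5H5)2TiCl2, 15 mol %], Mn, 2,4,6-collidine·HCl, 1,4-cyclohexadiene, THF, rt
Reagents that add atoms: none
Why: In this reductive radical opening of a 2,3-epoxy alcohol to a 1,3-diol, Cp2TiCl (trivalent titanium) cleaves the C5–O bond to the tertiary C5 radical while oxygen stays on C6 with its β configuration, and hydrogen-atom transfer from cyclohexadiene arrives on the α face because the β face carries the pseudo-axial C1 methyl and both oxygen substituents, setting 5α-H (S, trans fusion).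

**Fragment 3 (aroyl part)**

Step 8
Reactants: 15 benzene-1,2-diol (catechol)
Product: 16 2-methoxyphenol
Conditions: MeI (0.9 equiv), K2CO3 (1.0 equiv), acetone, reflux
Reagents that add atoms: iodomethane CI
Why: In this Williamson ether synthesis with sub-stoichiometric MeI and one equivalent of weak base only one of the two equivalent phenols is methylated, and leftover catechol is washed out with water.

Step 9
Reactants: 16 2-methoxyphenol
Product: 17 4-bromo-2-methoxyphenol
Conditions: NBS, MeCN, 0 °C
Reagents that add atoms: N-bromosuccinimide O=C1CCC(=O)N1Br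
Why: In this electrophilic aromatic bromination the free OH is the stronger director and its para position is open, so the 4-bromo isomer dominates.

Step 10
Reactants: 17 4-bromo-2-methoxyphenol
Product: 18 (4-bromo-2-methoxyphenoxy)(tert-butyl)dimethylsilane
Conditions: TBSCl, imidazole, DMF, rt
Reagents that add atoms: tert-butyldimethylsilyl chloride CC(C)(C)[Si](C)(C)Cl
Why: Standard imidazole-promoted silylation masks the phenol against the organolithium, acylation and peracid steps and is removable by fluoride under near-neutral conditions.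

Step 11
Reactants: 18 (4-bromo-2-methoxyphenoxy)(tert-butyl)dimethylsilane
Product: 20 4-{[tert-butyl(dimethyl)silyl]oxy}-3-methoxybenzoic acid, via aryllithium 19 (not isolated)
Conditions: n-BuLi, THF, −78 °C; CO2; then 1 M HCl to pH 3, 0 °C
Reagents that add atoms: carbon dioxide O=C=O
Why: Bromine–lithium exchange is faster than any directed lithiation at −78 °C, carboxylation of the aryllithium is reliable, and the aryl silyl ether survives the brief cold acidification.

**End game**

Step 12
Reactants: 14 (3R,3aS,4R,8aR)-6,8a-dimethyl-3-(propan-2-yl)-1,2,3,3a,4,5,8,8a-octahydroazulene-3,4-diol; 20 4-{[tert-butyl(dimethyl)silyl]oxy}-3-methoxybenzoic acid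
Product: 21 (3R,3aS,4R,8aR)-3-hydroxy-6,8a-dimethyl-3-(propan-2-yl)-1,2,3,3a,4,5,8,8a-octahydroazulen-4-yl 4-{[tert-butyl(dimethyl)silyl]oxy}-3-methoxybenzoate
Conditions: DCC (1.5 equiv), DMAP (1.0 equiv), toluene, 60 °C
Reagents that add atoms: none
Why: In this Steglich esterification the acylpyridinium ion from 20 acylates the secondary 6β-OH while the tertiary 4β-OH is inert, and C6 keeps its configuration because its C–O bond is not broken.

Step 13
Reactants: 21 (3R,3aS,4R,8aR)-3-hydroxy-6,8a-dimethyl-3-(propan-2-yl)-1,2,3,3a,4,5,8,8a-octahydroazulen-4-yl 4-{[tert-butyl(dimethyl)silyl]oxy}-3-methoxybenzoate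
Product: 22 (1R,4R,5S,6R,8R,9S)-8,9-epoxy-4-hydroxydaucan-6-yl 4-{[tert-butyl(dimethyl)silyl]oxy}-3-methoxybenzoate
Conditions: mCPBA (1.1 equiv), CH2Cl2/sat. aq. NaHCO3, 0 °C
Reagents that add atoms: 3-chloroperoxybenzoic acid OOC(=O)c1cccc(Cl)c1
Why: In this Prilezhaev epoxidation of the only remaining alkene the peracid comes from the α face because the β face of ring B is screened by the pseudo-axial C1 methyl and the 6β-aroyloxy group, which sets C8 (R) and C9 (S), and the buffer prevents acid-induced attack of the 4β-OH on the oxirane.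

Step 14
Reactants: 22 (1R,4R,5S,6R,8R,9S)-8,9-epoxy-4-hydroxydaucan-6-yl 4-{[tert-butyl(dimethyl)silyl]oxy}-3-methoxybenzoate
Product: 23 (1R,4R,5S,6R,8R,9S)-8,9-epoxy-4-hydroxydaucan-6-yl 4-hydroxy-3-methoxybenzoate
Conditions: TBAF, AcOH (1:1), THF, 0 °C
Reagents that add atoms: none
Why: Acetic-acid-buffered fluoride cleaves the labile aryl silyl ether within minutes without opening the trisubstituted epoxide, cleaving the ester or touching any stereocentre.

**Compound list**
1 | prop-2-yn-1-ol | C#CCO | starting material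
2 | bromomagnesium (Z)-3-(bromomagnesio)-2-methylprop-2-en-1-olate (Mg cis to CH2O) | Br[Mg]/C=C(/C)CO[Mg]Br | intermediate
3 | (Z)-3-iodo-2-methylprop-2-en-1-ol | I/C=C(/C)CO | intermediate
4 | [(1R,2R)-2-iodo-1-methylcyclopropyl]methanol (I cis to CH2OH) | I[C@@H]1C[C@]1(C)CO | intermediate
5 | (1R,2R)-2-iodo-1-methylcyclopropane-1-carbaldehyde | I[C@@H]1C[C@]1(C)C=O | intermediate
6 | (1R,2R)-1-ethenyl-2-iodo-1-methylcyclopropane (I cis to vinyl) | I[C@@H]1C[C@]1(C)C=C | intermediate
7 | 2-bromo-3-methylcyclopent-2-en-1-one | CC1=C(Br)C(=O)CC1 | starting material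
8 | (1R)-2-bromo-3-methyl-1-(propan-2-yl)cyclopent-2-en-1-ol | CC1=C(Br)[C@](O)(C(C)C)CC1 | intermediate
9 | [(1R,2S)-2-ethenyl-2-methylcyclopropyl]lithium (Li cis to vinyl, same spatial arrangement as 6) | [Li][C@@H]1C[C@]1(C)C=C | intermediate
10 | bromo[(1R,2R)-2-ethenyl-2-methylcyclopropyl]zinc (Zn cis to vinyl) | Br[Zn][C@@H]1C[C@]1(C)C=C | intermediate
11 | (1R)-2-[(1R,2R)-2-ethenyl-2-methylcyclopropyl]-3-methyl-1-(propan-2-yl)cyclopent-2-en-1-ol | CC1=C([C@@H]2C[C@]2(C)C=C)[C@](O)(C(C)C)CC1 | intermediate
12 | (3R,8aR)-6,8a-dimethyl-3-(propan-2-yl)-1,2,3,5,8,8a-hexahydroazulen-3-ol, i.e. (1R,4R)-dauca-5,8-dien-4-ol | CC1=CC[C@@]2(C)CC[C@@](O)(C(C)C)C2=CC1 | intermediate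
13 | (1R,4R,5S,6R)-5,6-epoxydauc-8-en-4-ol (5β,6β-epoxide, cis to 4β-OH) | CC1=CC[C@@]2(C)CC[C@@](O)(C(C)C)[C@]23O[C@@H]3C1 | intermediate
14 | (3R,3aS,4R,8aR)-6,8a-dimethyl-3-(propan-2-yl)-1,2,3,3a,4,5,8,8a-octahydroazulene-3,4-diol (4β,6β-diol, 5α-H) | CC1=CC[C@@]2(C)CC[C@@](O)(C(C)C)[C@@H]2[C@H](O)C1 | intermediate
15 | benzene-1,2-diol | Oc1ccccc1O | starting material
16 | 2-methoxyphenol | COc1ccccc1O | intermediate
17 | 4-bromo-2-methoxyphenol | COc1cc(Br)ccc1O | intermediate
18 | (4-bromo-2-methoxyphenoxy)(tert-butyl)dimethylsilane | COc1cc(Br)ccc1O[Si](C)(C)C(C)(C)C | intermediate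
19 | (4-{[tert-butyl(dimethyl)silyl]oxy}-3-methoxyphenyl)lithium | COc1cc([Li])ccc1O[Si](C)(C)C(C)(C)C | intermediate
20 | 4-{[tert-butyl(dimethyl)silyl]oxy}-3-methoxybenzoic acid | COc1cc(C(=O)O)ccc1O[Si](C)(C)C(C)(C)C | intermediate
21 | (3R,3aS,4R,8aR)-3-hydroxy-6,8a-dimethyl-3-(propan-2-yl)-1,2,3,3a,4,5,8,8a-octahydroazulen-4-yl 4-{[tert-butyl(dimethyl)silyl]oxy}-3-methoxybenzoate | COc1cc(C(=O)O[C@@H]2CC(C)=CC[C@@]3(C)CC[C@@](O)(C(C)C)[C@H]23)ccc1O[Si](C)(C)C(C)(C)C | intermediate
22 | (1R,4R,5S,6R,8R,9S)-8,9-epoxy-4-hydroxydaucan-6-yl 4-{[tert-butyl(dimethyl)silyl]oxy}-3-methoxybenzoate (8α,9α-epoxide) | COc1cc(C(=O)O[C@@H]2C[C@@]3(C)O[C@H]3C[C@@]3(C)CC[C@@](O)(C(C)C)[C@H]23)ccc1O[Si](C)(C)C(C)(C)C | intermediate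
23 | (1R,4R,5S,6R,8R,9S)-8,9-epoxy-4-hydroxydaucan-6-yl 4-hydroxy-3-methoxybenzoate (CNP0254293.2) | COc1cc(C(=O)O[C@@H]2C[C@@]3(C)O[C@H]3C[C@@]3(C)CC[C@@](O)(C(C)C)[C@H]23)ccc1O | target

**Counts**
Total steps: 14. Longest linear sequence: 9 steps (1, 2, 3, 5, 6, 7, 12, 13, 14).

**Three steps most likely to fail**

Step 4 (the proposed new step). A secondary Grignard reagent may reduce the ketone by β-hydride transfer or add without the catalyst, giving low yield or low ee. The fallback uses known chemistry and moves the isopropyl addition behind ring B formation, so that the C1 stereocentre controls C4. It sets out from 7 and from zinc reagent 10, made from 6 as in step 5.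
- Negishi coupling of 10 with 7 (Pd(OAc)2, SPhos, THF, rt) gives 2-[(1R,2R)-2-ethenyl-2-methylcyclopropyl]-3-methylcyclopent-2-en-1-one F1.
- Heating in toluene rearranges F1 to the bicyclic dienone (8aR)-6,8a-dimethyl-1,2,5,8-tetrahydroazulen-3(8aH)-one F2.
- i-PrMgCl/CeCl3 in THF at −78 °C adds to the C4 carbonyl anti to the pseudo-axial angular methyl. The fallback comes back to the route at 12.

Step 5. The alkenyl bromide is tetrasubstituted and flanked by a tertiary carbinol. The vinyl group of the zinc reagent may interfere with palladium, and zinc salts may ionise the allylic alcohol on heating. The fallback installs the second vinyl group only after the C5–C6 bond exists. It sets out from 4 and 8.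
- Silylation of 4 (TBSCl, imidazole) gives tert-butyl{[(1R,2R)-2-iodo-1-methylcyclopropyl]methoxy}dimethylsilane F3.
- Iodine–lithium exchange and ZnBr2 give bromo[(1R,2R)-2-({[tert-butyl(dimethyl)silyl]oxy}methyl)-2-methylcyclopropyl]zinc F4.
- Negishi coupling with 8 gives (1R)-2-[(1R,2S)-2-({[tert-butyl(dimethyl)silyl]oxy}methyl)-2-methylcyclopropyl]-3-methyl-1-(propan-2-yl)cyclopent-2-en-1-ol F5.
- TBAF gives (1R)-2-[(1R,2S)-2-(hydroxymethyl)-2-methylcyclopropyl]-3-methyl-1-(propan-2-yl)cyclopent-2-en-1-ol F6.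
- Dess–Martin oxidation of the primary alcohol gives the cyclopropanecarbaldehyde analogue of 11 (CHO in place of vinyl, all stereocentres unchanged) F7.
- Wittig methylenation then comes back to the route at 11, which is heated in toluene, free of metal salts, to give 12.

Step 13. The α-face preference of the peracid is inferred from shielding and is not proven, and the 4β-OH could steer the reagent to the β face. The fallback inverts the facial outcome by a halohydrin route. It sets out from 21.
- NBS in aqueous acetone forms the bromonium ion on the face the peracid prefers. Water opens it anti at tertiary C8 to give the 8α-hydroxy-9β-bromo adduct of 21 F8.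
- K2CO3 in acetone closes the oxirane by backside displacement of bromide. The fallback comes back to the route at 22.

**Further compounds**
F1 | step 4 | 2-[(1R,2R)-2-ethenyl-2-methylcyclopropyl]-3-methylcyclopent-2-en-1-one | CC1=C([C@@H]2C[C@]2(C)C=C)C(=O)CC1
F2 | step 4 | (8aR)-6,8a-dimethyl-1,2,5,8-tetrahydroazulen-3(8aH)-one | CC1=CC[C@@]2(C)CCC(=O)C2=CC1
F3 | step 5 | tert-butyl{[(1R,2R)-2-iodo-1-methylcyclopropyl]methoxy}dimethylsilane | I[C@@H]1C[C@]1(C)CO[Si](C)(C)C(C)(C)C
F4 | step 5 | bromo[(1R,2R)-2-({[tert-butyl(dimethyl)silyl]oxy}methyl)-2-methylcyclopropyl]zinc | Br[Zn][C@@H]1C[C@]1(C)CO[Si](C)(C)C(C)(C)C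
F5 | step 5 | (1R)-2-[(1R,2S)-2-({[tert-butyl(dimethyl)silyl]oxy}methyl)-2-methylcyclopropyl]-3-methyl-1-(propan-2-yl)cyclopent-2-en-1-ol | CC1=C([C@@H]2C[C@]2(C)CO[Si](C)(C)C(C)(C)C)[C@](O)(C(C)C)CC1
F6 | step 5 | (1R)-2-[(1R,2S)-2-(hydroxymethyl)-2-methylcyclopropyl]-3-methyl-1-(propan-2-yl)cyclopent-2-en-1-ol | CC1=C([C@@H]2C[C@]2(C)CO)[C@](O)(C(C)C)CC1
F7 | step 5 | cyclopropanecarbaldehyde analogue of 11 (CHO in place of vinyl, all stereocentres unchanged) | CC1=C([C@@H]2C[C@]2(C)C=O)[C@](O)(C(C)C)CC1
F8 | step 13 | 8α-hydroxy-9β-bromo adduct of 21 | COc1cc(C(=O)O[C@@H]2C[C@@](C)(O)[C@H](Br)C[C@@]3(C)CC[C@@](O)(C(C)C)[C@H]23)ccc1O[Si](C)(C)C(C)(C)C
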